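**Retrosynthetic overview**
- Target 34 comes from 32 by desilylation and hydrogenolysis. The C3–CH2 bond to ring A is cut back to the enolate of lactone 28 and bromide 30 (trans-selective alkylation).
- The lactone (ring D) is the only ring built; rings A, B and C are bought as arenes. It comes from an Evans alkylation of pentenoyl imide 21 with the ring B benzylic bromide 17 (sets C4), then reduction, alkene cleavage and lactol oxidation.
- Bromide 17 comes from ester 13 by C–B oxidation, silylation, ester reduction and bromination.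
- Ester 13 comes from one three-component conjunctive coupling of ring C aryllithium 11, (Z)-alkenyl boronate 8 and ring B triflate 3. It forms the ring C–carbinol carbon bond and the ring B–neighbouring carbon bond.
- Feature used: in the side chain on ring B, the carbinol carbon carries ring C and OH, and the adjacent carbon carries ring B and CH2OH, in the anti (1R,2R) relation. This is the pattern left by anti addition of two aryl groups across a (Z)-B–CH=CH–CH2O unit, followed by C–B to C–O exchange with retention.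

Key step: step 6

Remark: the boron ligand is the hindered cis-diol 5 instead of pinacol, because β-substituted alkenyl pinacol boronates tend to undergo direct Suzuki–Miyaura coupling; the enantiomer of the ferrocenyl bisphosphine that leads to the (1R,2R) series is to be fixed in a model coupling (both enantiomers are sold), and ate complex 12 is drawn without configuration at boron.

Shorthand in names: ArBC = 4-(benzyloxy)-3-methoxy-5-[(1R,2R)-1-(4-benzyloxy-3-methoxyphenyl)-1,3-bis(tert-butyldimethylsilyloxy)propan-2-yl]phenyl.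

**Route**

Step 1
Reactants: 1 methyl 3,4-dihydroxy-5-methoxybenzoate
Product: 2 methyl 4-(benzyloxy)-3-hydroxy-5-methoxybenzoate
Conditions: BnBr (1.0 equiv), NaHCO3, NaI (cat.), DMF, 40 °C
Reagents that add atoms: benzyl bromide, BrCc1ccccc1
Why: The 4-OH, para to the ester, is the more acidic phenol, so the weak base should form its phenoxide selectively and Williamson etherification should occur there.

Step 2
Reactants: 2 methyl 4-(benzyloxy)-3-hydroxy-5-methoxybenzoate
Product: 3 methyl 4-(benzyloxy)-3-methoxy-5-(trifluoromethylsulfonyloxy)benzoate (ring B triflate)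
Conditions: Tf2O, pyridine, CH2Cl2, 0 °C
Reagents that add atoms: triflic anhydride, O=S(=O)(OS(=O)(=O)C(F)(F)F)C(F)(F)F
Why: O-Sulfonylation of the remaining phenol is a standard aryl triflate synthesis that leaves the ester and benzyl ether untouched.

Step 3
Reactants: 4 acenaphthylene-1,2-dione
Product: 5 cis-1,2-dimethyl-1,2-dihydroacenaphthylene-1,2-diol (meso)
Conditions: AlMe3 (excess), toluene, 0 °C to rt; aqueous Rochelle salt; recrystallisation
Reagents that add atoms: trimethylaluminium, C[Al](C)C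
Why: Double 1,2-addition of methyl to the 1,2-diketone should give the ditertiary diol, the second methyl adding anti to the bulky aluminium alkoxide to favour the cis isomer, which is purified by crystallisation and is the only isomer able to bridge boron.

Step 4
Reactants: 6 tert-butyldimethyl(prop-2-yn-1-yloxy)silane; 5 cis-1,2-dimethyl-1,2-dihydroacenaphthylene-1,2-diol
Product: 8 (Z)-3-(tert-butyldimethylsilyloxy)prop-1-enylboronic ester of diol 5, via alkenyl catechol boronate 7 (not isolated)
Conditions: catecholborane, [Rh(cod)Cl]2 (cat.), P(i-Pr)3, Et3N, cyclohexane, rt; then 5, rt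
Reagents that add atoms: catecholborane, B1Oc2ccccc2O1
Why: Rhodium-catalysed trans-hydroboration of the terminal alkyne through a rhodium vinylidene should place boron and the CH2OTBS group cis (Z), and diol exchange of the labile catechol ester with 5 should give the silica-stable boronate.

Step 5
Reactants: 9 4-bromo-2-methoxyphenol
Product: 10 1-(benzyloxy)-4-bromo-2-methoxybenzene
Conditions: BnBr, K2CO3, DMF, rt
Reagents that add atoms: benzyl bromide, BrCc1ccccc1
Why: Williamson etherification of the phenol is reliable and leaves the aryl bromide for halogen–lithium exchange.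

Step 6
Reactants: 10 1-(benzyloxy)-4-bromo-2-methoxybenzene; 8 (Z)-alkenyl boronate of diol 5; 3 ring B triflate
Product: 13 methyl 4-(benzyloxy)-3-methoxy-5-[(1R,2R)-1-(4-benzyloxy-3-methoxyphenyl)-1-boryl-3-(tert-butyldimethylsilyloxy)propan-2-yl]benzoate (boron held by diol 5), via aryllithium 11 (not isolated), via lithium boron ate complex 12 (not isolated)
Conditions: t-BuLi (2 equiv), Et2O, −78 °C; then 8, −78 °C to rt; solvent exchange to THF; Pd(OAc)2 (2 mol%), MandyPhos ferrocenyl bisphosphine C52H50FeN2P2 (2.4 mol%), KOTf, 3, 60 °C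
Reagents that add atoms: none
Why: Zerovalent palladium, formed in the flask from Pd(OAc)2 and the bisphosphine, should insert into the C–OTf bond of 3, and the resulting cationic arylpalladium complex (divalent palladium) should bind the alkene of ate complex 12 instead of transmetallating. The ring C aryl group then shifts from boron to the boron-bearing carbon anti to palladium (1,2-metallate shift), and reductive elimination with retention joins the neighbouring carbon to ring B; the closest known reaction type is the palladium-catalysed conjunctive cross-coupling of β-substituted alkenylboron ate complexes with aryl triflates. No ring is closed. The relative configuration of the two new stereocentres follows from stereospecific anti addition of the two aryl groups across the Z alkene, and the chiral bisphosphine on palladium selects the alkene face and so the absolute (1R,2R) configuration. The step needs the metallate shift to win over direct aryl transfer (Suzuki–Miyaura coupling), which the hindered diol 5 on boron and halide-free cationic palladium (KOTf takes up bromide) should secure, and it needs reductive elimination to outrun β-hydride and β-silyloxy elimination, which the wide-bite-angle ligand and the poor leaving ability of the silyloxy group should favour.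

Step 7
Reactants: 13 boronate from step 6
Product: 14 methyl 4-(benzyloxy)-3-methoxy-5-[(1R,2R)-1-(4-benzyloxy-3-methoxyphenyl)-3-(tert-butyldimethylsilyloxy)-1-hydroxypropan-2-yl]benzoate
Conditions: NaBO3·4H2O, THF/H2O, rt
Reagents that add atoms: sodium perborate, [Na+].[Na+].O[B-]1(O)OO[B-](O)(O)OO1
Why: Peroxide oxidation of the C–B bond proceeds by 1,2-shift of carbon from boron to oxygen with retention, and the mild perborate should spare the methyl ester and silyl ether.

Step 8
Reactants: 14 secondary alcohol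
Product: 15 methyl 4-(benzyloxy)-3-methoxy-5-[(1R,2R)-1-(4-benzyloxy-3-methoxyphenyl)-1,3-bis(tert-butyldimethylsilyloxy)propan-2-yl]benzoate
Conditions: TBSOTf, 2,6-lutidine, CH2Cl2, −78 to 0 °C
Reagents that add atoms: tert-butyldimethylsilyl triflate, CC(C)(C)[Si](C)(C)OS(=O)(=O)C(F)(F)F
Why: Silyl triflate with a hindered base silylates hindered benzylic alcohols, and the bis-silyl ether should carry the chain through the enolate and hydride steps.

Step 9
Reactants: 15 bis-silyl ether ester
Product: 16 (ArBC)methanol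
Conditions: i-Bu2AlH (3 equiv), CH2Cl2, −78 to 0 °C; aqueous Rochelle salt
Reagents that add atoms: none
Why: Hydride reduction of the benzoate to the benzylic alcohol is standard and leaves silyl and benzyl ethers intact.

Step 10
Reactants: 16 (ArBC)methanol
Product: 17 (ArBC)methyl bromide
Conditions: CBr4, PPh3, CH2Cl2, 0 °C; used at once
Reagents that add atoms: carbon tetrabromide, BrC(Br)(Br)Br
Why: The Appel reaction converts the primary benzylic alcohol into the bromide under neutral conditions that the silyl ethers tolerate.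

Step 11
Reactants: 18 (R)-4-benzyloxazolidin-2-one; 19 pent-4-enoyl chloride
Product: 21 (R)-4-benzyl-3-(pent-4-enoyl)oxazolidin-2-one, via N-lithio oxazolidinone 20 (not isolated)
Conditions: n-BuLi, THF, −78 °C; then 19
Reagents that add atoms: none
Why: N-Acylation of the lithiated oxazolidinone with an acid chloride is the standard entry to Evans imides.

Step 12
Reactants: 21 (R)-4-benzyl-3-(pent-4-enoyl)oxazolidin-2-one (excess); 17 (ArBC)methyl bromide
Product: 23 (R)-4-benzyl-3-[(2S)-2-(ArBC-methyl)pent-4-enoyl]oxazolidin-2-one, via sodium Z-enolate 22 (not isolated)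
Conditions: NaN(SiMe3)2, THF, −78 °C; then 17, −78 to −30 °C
Reagents that add atoms: none
Why: In the Evans alkylation the chelated Z-enolate is attacked by the benzylic bromide on the face opposite the auxiliary benzyl group, which sets the (2S) centre that becomes lactone C4 (R).

Step 13
Reactants: 23 alkylated imide
Product: 24 (2S)-2-(ArBC-methyl)pent-4-en-1-ol
Conditions: LiBH4, H2O (1 equiv), Et2O/THF, 0 °C
Reagents that add atoms: none
Why: Reductive cleavage of the imide with LiBH4 should give the primary alcohol without touching the stereocentre and return the auxiliary.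

Step 14
Reactants: 24 (2S)-2-(ArBC-methyl)pent-4-en-1-ol
Product: 27 (4R)-4-(ArBC-methyl)tetrahydrofuran-2-ol (both anomers), via triol 25 (not isolated), via hydroxy aldehyde 26 (not isolated)
Conditions: OsO4 (cat.), NaIO4, 2,6-lutidine, dioxane/H2O, rt
Reagents that add atoms: sodium periodate, [Na+].[O-]I(=O)(=O)=O; osmium tetroxide (catalytic oxygen carrier), O=[Os](=O)(=O)=O
Why: Lemieux–Johnson cleavage of the terminal alkene gives the aldehyde, which the primary alcohol traps as the five-membered lactol, while the electron-rich arenes are not oxidised.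

Step 15
Reactants: 27 lactol
Product: 28 (4R)-4-(ArBC-methyl)dihydrofuran-2(3H)-one
Conditions: TEMPO (cat.), PhI(OAc)2, CH2Cl2, rt
Reagents that add atoms: none
Why: Oxoammonium oxidation of the lactol to the γ-lactone is mild, and no other free hydroxyl group is present.

Step 16
Reactants: 29 (4-benzyloxy-3-methoxyphenyl)methanol
Product: 30 4-(benzyloxy)-3-methoxybenzyl bromide
Conditions: PBr3, Et2O, 0 °C; used fresh
Reagents that add atoms: phosphorus tribromide, BrP(Br)Br
Why: Bromination of an electron-rich benzylic alcohol with PBr3 is a standard substitution.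

Step 17
Reactants: 28 (4R)-lactone; 30 4-(benzyloxy)-3-methoxybenzyl bromide
Product: 32 (3R,4R)-3-(4-benzyloxy-3-methoxybenzyl)-4-(ArBC-methyl)dihydrofuran-2(3H)-one, via lithium enolate 31 (not isolated)
Conditions: LiN(SiMe3)2, THF, −78 °C; then 30, DMPU, −78 to −40 °C
Reagents that add atoms: none
Why: Lactone enolate alkylation takes the bromide on the face anti to the C4 benzyl substituent, which should set C3 as R and give the trans-dibenzyl lactone.

Step 18
Reactants: 32 fully protected trans-lactone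
Product: 33 (3R,4R)-3-(4-benzyloxy-3-methoxybenzyl)-4-{4-(benzyloxy)-3-[(1R,2R)-1-(4-benzyloxy-3-methoxyphenyl)-1,3-dihydroxypropan-2-yl]-5-methoxybenzyl}dihydrofuran-2(3H)-one
Conditions: HF·pyridine, pyridine, THF, 0 °C to rt
Reagents that add atoms: none
Why: Buffered fluoride desilylation removes both silyl ethers without ionising the benzylic C–O bond or opening the lactone.

Step 19
Reactants: 33 tris(benzyl ether) diol
Product: 34 (3R,4R)-3-(4-hydroxy-3-methoxybenzyl)-4-{4-hydroxy-3-[(1R,2R)-1,3-dihydroxy-1-(4-hydroxy-3-methoxyphenyl)propan-2-yl]-5-methoxybenzyl}dihydrofuran-2(3H)-one (target)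
Conditions: H2 (1 atm), Pd/C (10%), EtOAc/EtOH, rt; stopped at full debenzylation
Reagents that add atoms: none
Why: Hydrogenolysis of aryl benzyl ethers over Pd/C under neutral conditions is fast and should leave the benzylic hydroxyl group, the lactone and all four stereocentres unchanged.

**Compound list**
1 | methyl 3,4-dihydroxy-5-methoxybenzoate | COC(=O)c1cc(O)c(O)c(OC)c1 | starting material
2 | methyl 4-(benzyloxy)-3-hydroxy-5-methoxybenzoate | COC(=O)c1cc(O)c(OCc2ccccc2)c(OC)c1 | intermediate
3 | methyl 4-(benzyloxy)-3-methoxy-5-(trifluoromethylsulfonyloxy)benzoate | COC(=O)c1cc(OC)c(OCc2ccccc2)c(OS(=O)(=O)C(F)(F)F)c1 | intermediate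
4 | acenaphthylene-1,2-dione | O=C1C(=O)c2cccc3cccc1c23 | starting material
5 | cis-1,2-dimethyl-1,2-dihydroacenaphthylene-1,2-diol | C[C@@]1(O)[C@](C)(O)c2cccc3cccc1c23 | intermediate
6 | tert-butyldimethyl(prop-2-yn-1-yloxy)silane | C#CCO[Si](C)(C)C(C)(C)C | starting material
7 | 2-[(Z)-3-(tert-butyldimethylsilyloxy)prop-1-enyl]-1,3,2-benzodioxaborole (not isolated) | CC(C)(C)[Si](C)(C)OC/C=C\B1Oc2ccccc2O1 | intermediate
8 | (Z)-3-(tert-butyldimethylsilyloxy)prop-1-enylboronic ester of diol 5 | CC(C)(C)[Si](C)(C)OC/C=C\B1O[C@@]2(C)c3cccc4cccc(c34)[C@@]2(C)O1 | intermediate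
9 | 4-bromo-2-methoxyphenol | COc1cc(Br)ccc1O | starting material
10 | 1-(benzyloxy)-4-bromo-2-methoxybenzene | COc1cc(Br)ccc1OCc1ccccc1 | intermediate
11 | 4-(benzyloxy)-3-methoxyphenyllithium (not isolated) | [Li]c1ccc(OCc2ccccc2)c(OC)c1 | intermediate
12 | lithium ate complex of 8 and 11 (not isolated) | [Li+].CC(C)(C)[Si](C)(C)OC/C=C\[B-]1(c2ccc(OCc3ccccc3)c(OC)c2)O[C@@]4(C)c5cccc6cccc(c56)[C@@]4(C)O1 | intermediate
13 | methyl 4-(benzyloxy)-3-methoxy-5-[(1R,2R)-1-(4-benzyloxy-3-methoxyphenyl)-1-boryl-3-(tert-butyldimethylsilyloxy)propan-2-yl]benzoate, boron esterified by diol 5 | COC(=O)c1cc(OC)c(OCc2ccccc2)c([C@H](CO[Si](C)(C)C(C)(C)C)[C@@H](B3O[C@@]6(C)c7cccc8cccc(c78)[C@@]6(C)O3)c4ccc(OCc5ccccc5)c(OC)c4)c1 | intermediate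
14 | methyl 4-(benzyloxy)-3-methoxy-5-[(1R,2R)-1-(4-benzyloxy-3-methoxyphenyl)-3-(tert-butyldimethylsilyloxy)-1-hydroxypropan-2-yl]benzoate | COC(=O)c1cc(OC)c(OCc2ccccc2)c([C@H](CO[Si](C)(C)C(C)(C)C)[C@@H](O)c4ccc(OCc5ccccc5)c(OC)c4)c1 | intermediate
15 | methyl 4-(benzyloxy)-3-methoxy-5-[(1R,2R)-1-(4-benzyloxy-3-methoxyphenyl)-1,3-bis(tert-butyldimethylsilyloxy)propan-2-yl]benzoate | COC(=O)c1cc(OC)c(OCc2ccccc2)c([C@H](CO[Si](C)(C)C(C)(C)C)[C@@H](O[Si](C)(C)C(C)(C)C)c4ccc(OCc5ccccc5)c(OC)c4)c1 | intermediate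
16 | (ArBC)methanol | OCc1cc(OC)c(OCc2ccccc2)c([C@H](CO[Si](C)(C)C(C)(C)C)[C@@H](O[Si](C)(C)C(C)(C)C)c4ccc(OCc5ccccc5)c(OC)c4)c1 | intermediate
17 | (ArBC)methyl bromide | BrCc1cc(OC)c(OCc2ccccc2)c([C@H](CO[Si](C)(C)C(C)(C)C)[C@@H](O[Si](C)(C)C(C)(C)C)c4ccc(OCc5ccccc5)c(OC)c4)c1 | intermediate
18 | (R)-4-benzyloxazolidin-2-one | O=C1N[C@H](Cc2ccccc2)CO1 | starting material
19 | pent-4-enoyl chloride | C=CCCC(=O)Cl | starting material
20 | N-lithio-(R)-4-benzyloxazolidin-2-one (not isolated) | [Li]N1[C@H](Cc2ccccc2)COC1=O | intermediate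
21 | (R)-4-benzyl-3-(pent-4-enoyl)oxazolidin-2-one | C=CCCC(=O)N1[C@H](Cc2ccccc2)COC1=O | intermediate
22 | sodium Z-enolate of 21 (not isolated) | [Na+].C=CC/C=C(\[O-])N1[C@H](Cc2ccccc2)COC1=O | intermediate
23 | (R)-4-benzyl-3-[(2S)-2-(ArBC-methyl)pent-4-enoyl]oxazolidin-2-one | C=CC[C@@H](Cc1cc(OC)c(OCc2ccccc2)c([C@H](CO[Si](C)(C)C(C)(C)C)[C@@H](O[Si](C)(C)C(C)(C)C)c5ccc(OCc6ccccc6)c(OC)c5)c1)C(=O)N3[C@H](Cc4ccccc4)COC3=O | intermediate
24 | (2S)-2-(ArBC-methyl)pent-4-en-1-ol | C=CC[C@H](CO)Cc1cc(OC)c(OCc2ccccc2)c([C@H](CO[Si](C)(C)C(C)(C)C)[C@@H](O[Si](C)(C)C(C)(C)C)c5ccc(OCc6ccccc6)c(OC)c5)c1 | intermediate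
25 | (4R)-4-(ArBC-methyl)pentane-1,2,5-triol, both C2 epimers (not isolated) | OCC(O)C[C@H](CO)Cc1cc(OC)c(OCc2ccccc2)c([C@H](CO[Si](C)(C)C(C)(C)C)[C@@H](O[Si](C)(C)C(C)(C)C)c5ccc(OCc6ccccc6)c(OC)c5)c1 | intermediate
26 | (3R)-3-(ArBC-methyl)-4-hydroxybutanal (not isolated) | O=CC[C@H](CO)Cc1cc(OC)c(OCc2ccccc2)c([C@H](CO[Si](C)(C)C(C)(C)C)[C@@H](O[Si](C)(C)C(C)(C)C)c5ccc(OCc6ccccc6)c(OC)c5)c1 | intermediate
27 | (4R)-4-(ArBC-methyl)tetrahydrofuran-2-ol, both anomers | OC1C[C@@H](Cc2cc(OC)c(OCc3ccccc3)c([C@H](CO[Si](C)(C)C(C)(C)C)[C@@H](O[Si](C)(C)C(C)(C)C)c4ccc(OCc5ccccc5)c(OC)c4)c2)CO1 | intermediate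
28 | (4R)-4-(ArBC-methyl)dihydrofuran-2(3H)-one | O=C1C[C@@H](Cc2cc(OC)c(OCc3ccccc3)c([C@H](CO[Si](C)(C)C(C)(C)C)[C@@H](O[Si](C)(C)C(C)(C)C)c4ccc(OCc5ccccc5)c(OC)c4)c2)CO1 | intermediate
29 | (4-benzyloxy-3-methoxyphenyl)methanol | COc1cc(CO)ccc1OCc1ccccc1 | starting material
30 | 4-(benzyloxy)-3-methoxybenzyl bromide | COc1cc(CBr)ccc1OCc1ccccc1 | intermediate
31 | lithium enolate of 28 (not isolated) | [Li+].[O-]C1=C[C@@H](Cc2cc(OC)c(OCc3ccccc3)c([C@H](CO[Si](C)(C)C(C)(C)C)[C@@H](O[Si](C)(C)C(C)(C)C)c4ccc(OCc5ccccc5)c(OC)c4)c2)CO1 | intermediate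
32 | (3R,4R)-3-(4-benzyloxy-3-methoxybenzyl)-4-(ArBC-methyl)dihydrofuran-2(3H)-one | COc1cc(C[C@H]2C(=O)OC[C@@H]2Cc2cc(OC)c(OCc6ccccc6)c([C@H](CO[Si](C)(C)C(C)(C)C)[C@@H](O[Si](C)(C)C(C)(C)C)c3ccc(OCc7ccccc7)c(OC)c3)c2)ccc1OCc8ccccc8 | intermediate
33 | tris(benzyl ether) of the target (chain diol free) | COc1cc(C[C@H]2C(=O)OC[C@@H]2Cc2cc(OC)c(OCc6ccccc6)c([C@H](CO)[C@@H](O)c3ccc(OCc7ccccc7)c(OC)c3)c2)ccc1OCc8ccccc8 | intermediate
34 | (3R,4R)-3-(4-hydroxy-3-methoxybenzyl)-4-{4-hydroxy-3-[(1R,2R)-1,3-dihydroxy-1-(4-hydroxy-3-methoxyphenyl)propan-2-yl]-5-methoxybenzyl}dihydrofuran-2(3H)-one | COc1cc(C[C@H]2C(=O)OC[C@@H]2Cc2cc(OC)c(O)c([C@H](CO)[C@@H](O)c3ccc(O)c(OC)c3)c2)ccc1O | target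

**Step count**
Total: 19 steps. Longest linear sequence: 14 steps (steps 1, 2, 6, 7, 8, 9, 10, 12, 13, 14, 15, 17, 18, 19).

**Steps most likely to fail**

1. Step 6. Direct transfer of the ring C aryl group from boron to palladium, or β-hydride or β-silyloxy elimination from the alkylpalladium intermediate, may overtake the metallate shift, and the alkene face may be selected poorly. The fallback sets out from triflate 3 and comes back at alcohol 14.
   - Suzuki–Miyaura vinylation of 3 with potassium vinyltrifluoroborate (PdCl2(dppf), Et3N, n-PrOH, 90 °C) should give methyl 4-(benzyloxy)-3-methoxy-5-vinylbenzoate F1.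
   - Olefin cross-metathesis of F1 with allylboronic acid pinacol ester (second-generation Grubbs catalyst, CH2Cl2, 40 °C) should give the (E)-3-arylallyl pinacol boronate F2.
   - Allylboration of commercial 4-benzyloxy-3-methoxybenzaldehyde with F2 under a BINOL-derived chiral phosphoric acid (toluene, −30 °C) should pass through a chair Zimmerman–Traxler transition state. The E boronate gives the anti (1R,2S) homoallylic alcohol F3, the catalyst enantiomer being chosen for the (R) carbinol.
   - Ozonolysis of F3 (O3, CH2Cl2/MeOH, −78 °C, indicator end point) gives the α-aryl aldehyde F4, which is reduced in the same flask with NaBH4 to the diol F5.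
   - Selective silylation of the primary hydroxyl group of F5 (TBSCl, imidazole, CH2Cl2, 0 °C) gives 14.

2. Step 4. Competing syn hydroboration or later alkene isomerisation may erode the Z geometry, and exchange of catechol for the hindered diol 5 may stall. The fallback sets out from alkyne 6 and comes back at boronate 8.
   - Deprotonation of 6 (n-BuLi, THF, −78 °C) gives lithium acetylide F6, which with B(OiPr)3 and then anhydrous HCl in Et2O gives diisopropyl alkynylboronate F7.
   - Exchange of F7 with diol 5 gives the alkynylboronic ester F8.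
   - Syn hydrozirconation of F8 with Cp2Zr(H)Cl (THF, rt) gives the 1-boryl-1-zirconocenyl alkene F9. Hydrolysis of its C–Zr bond with retention leaves boron cis to the CH2OTBS group and gives 8.

3. Step 19. Hydrogenolysis of the benzylic C–OH bond next to ring C may accompany cleavage of the three benzyl ethers. The fallback sets out from 32 and comes back at target 34.
   - Hydrogenolysis of 32 (H2, Pd/C, EtOAc), with the benzylic oxygen still silylated, should give the triphenol bis-silyl ether F10.
   - Desilylation of F10 with Et3N·3HF (THF, rt) then gives 34.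

Further compounds
F1 | step 6 | methyl 4-(benzyloxy)-3-methoxy-5-vinylbenzoate | COC(=O)c1cc(OC)c(OCc2ccccc2)c(C=C)c1
F2 | step 6 | methyl 4-(benzyloxy)-3-methoxy-5-[(E)-3-(4,4,5,5-tetramethyl-1,3,2-dioxaborolan-2-yl)prop-1-enyl]benzoate | COC(=O)c1cc(OC)c(OCc2ccccc2)c(/C=C/CB3OC(C)(C)C(C)(C)O3)c1
F3 | step 6 | methyl 4-(benzyloxy)-3-methoxy-5-[(1R,2S)-1-(4-benzyloxy-3-methoxyphenyl)-1-hydroxybut-3-en-2-yl]benzoate | COC(=O)c1cc(OC)c(OCc2ccccc2)c([C@H](C=C)[C@@H](O)c4ccc(OCc5ccccc5)c(OC)c4)c1
F4 | step 6 | methyl 4-(benzyloxy)-3-methoxy-5-[(1R,2S)-1-(4-benzyloxy-3-methoxyphenyl)-1-hydroxy-3-oxopropan-2-yl]benzoate (not isolated) | COC(=O)c1cc(OC)c(OCc2ccccc2)c([C@H](C=O)[C@@H](O)c4ccc(OCc5ccccc5)c(OC)c4)c1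
F5 | step 6 | methyl 4-(benzyloxy)-3-methoxy-5-[(1R,2R)-1-(4-benzyloxy-3-methoxyphenyl)-1,3-dihydroxypropan-2-yl]benzoate | COC(=O)c1cc(OC)c(OCc2ccccc2)c([C@H](CO)[C@@H](O)c4ccc(OCc5ccccc5)c(OC)c4)c1
F6 | step 4 | lithium 3-(tert-butyldimethylsilyloxy)prop-1-ynide (not isolated) | [Li]C#CCO[Si](C)(C)C(C)(C)C
F7 | step 4 | diisopropyl 3-(tert-butyldimethylsilyloxy)prop-1-ynylboronate (not isolated) | CC(C)OB(C#CCO[Si](C)(C)C(C)(C)C)OC(C)C
F8 | step 4 | 3-(tert-butyldimethylsilyloxy)prop-1-ynylboronic ester of diol 5 | CC(C)(C)[Si](C)(C)OCC#CB1O[C@@]2(C)c3cccc4cccc(c34)[C@@]2(C)O1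
F9 | step 4 | 1-boryl-1-(chlorozirconocenyl) alkene from F8 (not isolated) | CC(C)(C)[Si](C)(C)OC/C=C(/[Zr](Cl)(C1C=CC=C1)C1C=CC=C1)B1O[C@@]2(C)c3cccc4cccc(c34)[C@@]2(C)O1
F10 | step 19 | (3R,4R)-3-(4-hydroxy-3-methoxybenzyl)-4-{4-hydroxy-3-[(1R,2R)-1-(4-hydroxy-3-methoxyphenyl)-1,3-bis(tert-butyldimethylsilyloxy)propan-2-yl]-5-methoxybenzyl}dihydrofuran-2(3H)-one | COc1cc(C[C@H]2C(=O)OC[C@@H]2Cc2cc(OC)c(O)c([C@H](CO[Si](C)(C)C(C)(C)C)[C@@H](O[Si](C)(C)C(C)(C)C)c3ccc(O)c(OC)c3)c2)ccc1O
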